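Everything rests on opening the benzenoid ring of the indole at C3a–C4 and C7–C7a. This exploits the fact that C4–C5(Br)–C6(Br)–C7 is a symmetrical 2,3-dibromobutadiene unit spanning the C3a–C7a edge that the six-membered carbocycle shares with the five-membered nitrogen ring. The key step joins 3,4-dibromothiophene 1,1-dioxide, an electron-poor cyclic diene, to the enecarbamate C=C of commercial N-Boc-2,3-dihydropyrrole. Cycloaddition and sulfur dioxide loss forge both bonds, close the carbocycle and fix both bromines at C5 and C6 in one operation. Double dehydrogenation, Boc-directed C2 bromination, a one-flask Boc-to-methyl exchange and a C3 Mannich reaction complete the target.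

Key step: step 2

Remark: the target is achiral; every chiral intermediate is racemic, and the SMILES show one enantiomer.

Step 1
Reactants: 1 3,4-dibromothiophene
Product: 3 3,4-dibromothiophene 1,1-dioxide, via 3,4-dibromothiophene 1-oxide 2 (not isolated)
Conditions: dimethyldioxirane (3 equiv, about 0.08 M in acetone), CH2Cl2, 0 °C → rt; evaporation below 30 °C
Reagents that add atoms: dimethyldioxirane, CC1(C)OO1
Why: Dioxirane oxygen transfer to sulfur is a known sulfide-to-sulfone oxidation for thiophenes, the non-aromatic S-oxide 2 should be oxidised faster than aromatic 1 and so not accumulate, and the neutral volatile by-product lets the dimerisation-prone sulfone be isolated without heat, acid or base.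

Step 2
Reactants: 3 3,4-dibromothiophene 1,1-dioxide; 4 tert-butyl 2,3-dihydro-1H-pyrrole-1-carboxylate
Product: 6 tert-butyl cis-5,6-dibromo-2,3,3a,7a-tetrahydro-1H-indole-1-carboxylate (racemic; 3aS,7aS enantiomer drawn), via endo bridged sulfone adduct 5 (not isolated)
Conditions: 3 added over 6 h to 4 (3 equiv), 2,6-di-tert-butyl-4-methylpyridine (5 mol %), BHT (1 mol %), PhMe, 80 °C, argon sparge; quick filtration through Et3N-deactivated silica, used at once
Reagents that add atoms: none
Why: The sulfonyl group and the two bromines lower the LUMO of the non-aromatic diene 3, the carbamate nitrogen raises the HOMO of the C4=C5 alkene of 4, and the two combine in a concerted, asynchronous, suprafacial (4+2) cycloaddition to the strained 7-thianorbornene dioxide 5, which expels SO2 in a cheletropic retro-(4+1) step and unveils the C4=C5(Br)–C6(Br)=C7 diene of 6. The closest known reaction type is the inverse-electron-demand Diels–Alder annulation of halogenated thiophene 1,1-dioxides with alkenes and enol ethers with spontaneous SO2 extrusion. The six-membered carbocycle is closed by intermolecular (4+2) annulation across the C3a–C7a edge, both new bonds (C3a–C4 and C7–C7a) arising in the same pericyclic event while the five-membered ring is carried through unchanged. C3a and C7a are set together as the cis pair because addition to the ring-constrained Z-alkene is suprafacial, whereas the endo or exo sense affects only C4 and C7 of 5, which return to sp2, and no absolute control is needed since both centres vanish in step 3. Regiochemistry does not arise because 3 is symmetrical, so the selectivity required is cross-addition over self-dimerisation of 3, which the matched electron demand built into both partners secures and excess 4 with slow addition of 3 reinforces. The hindered base, BHT and the argon stream keep SO2-derived acid and radicals away from 4 and from the allylic C7a–N bond of 6, and the 80 °C ceiling avoids 1,5-hydrogen shifts that could move a bromine-bearing carbon to sp3.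

Step 3
Reactants: 6 tert-butyl cis-5,6-dibromo-2,3,3a,7a-tetrahydro-1H-indole-1-carboxylate
Product: 8 tert-butyl 5,6-dibromo-1H-indole-1-carboxylate, via N-Boc-5,6-dibromoindoline 7 (not isolated)
Conditions: DDQ (3 equiv), 1,4-dioxane, rt 1 h, then 100 °C
Reagents that add atoms: none
Why: In this quinone dehydrogenation, hydride abstraction from C7a–H (allylic and alpha to nitrogen) and proton loss from C3a should aromatise the carbocycle at room temperature before the carbamate can leave, and the slower known DDQ dehydrogenation of N-acylindolines then removes the hydrogens of the remaining sp3 carbons C2 and C3 on heating, erasing both stereocentres and leaving the sp2 C–Br bonds untouched.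

Step 4
Reactants: 8 tert-butyl 5,6-dibromo-1H-indole-1-carboxylate
Product: 10 tert-butyl 2,5,6-tribromo-1H-indole-1-carboxylate, via 2-lithio-N-Boc-5,6-dibromoindole 9 (not isolated)
Conditions: LiN(i-Pr)2 (1.15 equiv), THF, −78 °C, 30 min; then BrCl2C–CCl2Br (1.3 equiv), THF, −78 → −30 °C
Reagents that add atoms: 1,2-dibromo-1,1,2,2-tetrachloroethane, BrC(Cl)(Cl)C(Cl)(Cl)Br
Why: Carbamate-directed lithiation of N-Boc indoles by a lithium amide occurs at C2 and, unlike an alkyllithium, the amide cannot undergo bromine–lithium exchange at C5 or C6, after which bromophilic attack of 9 on the polyhaloethane transfers bromine with loss of tetrachloroethene.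

Step 5
Reactants: 10 tert-butyl 2,5,6-tribromo-1H-indole-1-carboxylate
Product: 12 2,5,6-tribromo-1-methyl-1H-indole, via sodium 2,5,6-tribromoindol-1-ide 11 (not isolated)
Conditions: NaOMe (solid, 1.1 equiv), THF–DMF, 0 °C; then MeI (1.5 equiv), 0 °C → rt
Reagents that add atoms: iodomethane, CI
Why: Nucleophilic acyl substitution by methoxide at the activated carbamate carbonyl of the N-acylindole releases the stabilised indolide 11 directly, and its SN2 N-methylation in the same flask means the sensitive N–H 2-bromoindole is never handled.

Step 6
Reactants: 12 2,5,6-tribromo-1-methyl-1H-indole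
Product: 14 2,5,6-tribromo-1-methylgramine, via gramine hydroiodide salt 13 (not isolated)
Conditions: dimethylmethyleneammonium iodide (1.5 equiv), MeCN, 60 °C; then aq. NaOH (1 M), CH2Cl2 extraction
Reagents that add atoms: dimethylmethyleneammonium iodide, C=[N+](C)C.[I-]
Why: The Mannich aminomethylation with a preformed iminium salt is an electrophilic substitution at C3, the only free and the most nucleophilic position of the pyrrole ring of 12, and the anhydrous acid-free medium avoids C3 protonation and hydrolysis of the 2-bromoindole to an oxindole.

Compound list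
1 | 3,4-dibromothiophene | Brc1cscc1Br | starting material
2 | 3,4-dibromothiophene 1-oxide | O=S1C=C(Br)C(Br)=C1 | intermediate
3 | 3,4-dibromothiophene 1,1-dioxide | O=S1(=O)C=C(Br)C(Br)=C1 | intermediate
4 | tert-butyl 2,3-dihydro-1H-pyrrole-1-carboxylate | CC(C)(C)OC(=O)N1CCC=C1 | starting material
5 | tert-butyl 5,6-dibromo-2,3,3a,4,7,7a-hexahydro-4,7-epithio-1H-indole-1-carboxylate 8,8-dioxide (endo adduct, pyrrolidine ring anti to the SO2 bridge, racemic) | CC(C)(C)OC(=O)N1CC[C@@H]2[C@H]1[C@@H]1C(Br)=C(Br)[C@H]2S1(=O)=O | intermediate
6 | tert-butyl cis-5,6-dibromo-2,3,3a,7a-tetrahydro-1H-indole-1-carboxylate (racemic, 3aS,7aS drawn) | CC(C)(C)OC(=O)N1CC[C@H]2C=C(Br)C(Br)=C[C@@H]12 | intermediate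
7 | tert-butyl 5,6-dibromo-2,3-dihydro-1H-indole-1-carboxylate | CC(C)(C)OC(=O)N1CCc2cc(Br)c(Br)cc12 | intermediate
8 | tert-butyl 5,6-dibromo-1H-indole-1-carboxylate | CC(C)(C)OC(=O)n1ccc2cc(Br)c(Br)cc12 | intermediate
9 | tert-butyl 5,6-dibromo-2-lithio-1H-indole-1-carboxylate | [Li]c1cc2cc(Br)c(Br)cc2n1C(=O)OC(C)(C)C | intermediate
10 | tert-butyl 2,5,6-tribromo-1H-indole-1-carboxylate | CC(C)(C)OC(=O)n1c(Br)cc2cc(Br)c(Br)cc12 | intermediate
11 | sodium 2,5,6-tribromoindol-1-ide | [Na+].Brc1cc2cc(Br)c(Br)cc2[n-]1 | intermediate
12 | 2,5,6-tribromo-1-methyl-1H-indole | Cn1c(Br)cc2cc(Br)c(Br)cc12 | intermediate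
13 | 2,5,6-tribromo-1-methylgramine hydroiodide | C[NH+](C)Cc1c(Br)n(C)c2cc(Br)c(Br)cc12.[I-] | intermediate
14 | 2,5,6-tribromo-1-methylgramine | CN(C)Cc1c(Br)n(C)c2cc(Br)c(Br)cc12 | target

Total step count: 6. Longest linear sequence: 6 (from 1).

Steps most likely to fail

Step 2. The cross-addition may need more heat than the non-aromatic product tolerates. Forcing it would invite acid-triggered C7a–N cleavage with aromatisation, hydrogen shifts, and more self-dimerisation of the sulfone. The fallback sets out from 4 and comes back at 7 by turning the 2π partner into an alkyne equivalent, so that the primary product aromatises at once to a robust indoline.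
- Br2 is added to 4 in CH2Cl2 at −78 °C to give tert-butyl trans-2,3-dibromopyrrolidine-1-carboxylate F1.
- Et3N in the same flask removes HBr through the N-acyliminium ion and gives tert-butyl 4-bromo-2,3-dihydro-1H-pyrrole-1-carboxylate F2.
- Slow addition of 3 to excess F2 in PhMe at 100–110 °C, with a hindered pyridine base (1.2 equiv), should give the 3a-bromo bridged sulfone adduct F3.
- Loss of SO2 then gives tert-butyl cis-3a,5,6-tribromo-2,3,3a,7a-tetrahydro-1H-indole-1-carboxylate F4.
- This diene has no hydrogen at C3a, so it cannot expel the carbamate. It aromatises by ionisation of the tertiary allylic C3a–Br bond and loss of the C7a proton, giving 7, which enters the heating phase of step 3.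

Step 3. The second dehydrogenation may stall, because the carbamate and two bromines slow hydride loss from C2 and C3. Long heating with the acidic hydroquinone may also strip the Boc group. The fallback sets out from 7 and comes back at 8, moving the oxidation onto the free amine.
- The reaction is stopped after the room-temperature phase (DDQ, 1.1 equiv) and 7 is isolated.
- TFA in CH2Cl2 followed by basic work-up gives 5,6-dibromoindoline F5.
- Activated MnO2 in CH2Cl2 at rt dehydrogenates this electron-rich indoline to 5,6-dibromo-1H-indole F6.
- Boc2O with catalytic DMAP in MeCN returns 8.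

Step 4. Deprotonation ortho to bromine at C4 or C7 may compete, followed by bromine migration or aryne formation. The Boc group may also shift from nitrogen to C2 on warming. The fallback sets out from 8 and comes back at 14, using no organolithium and reordering the last three operations.
- NaOMe and then MeI, as in step 5, convert 8 into 5,6-dibromo-1-methyl-1H-indole F7.
- Dimethylmethyleneammonium iodide in MeCN, followed by basic work-up, gives 5,6-dibromo-1-methylgramine F8.
- Electrophilic bromination with NBS (1.05 equiv) in AcOH–HCO2H then places bromine at C2, the only open position of the pyrrole ring, and gives 14 after basification. In this medium the side-chain amine is protonated, which shields it from oxidation and retro-Mannich fragmentation.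

Further compounds
F1 | step 2 | tert-butyl trans-2,3-dibromopyrrolidine-1-carboxylate (racemic) | CC(C)(C)OC(=O)N1CC[C@H](Br)[C@H]1Br
F2 | step 2 | tert-butyl 4-bromo-2,3-dihydro-1H-pyrrole-1-carboxylate | CC(C)(C)OC(=O)N1CCC(Br)=C1
F3 | step 2 | tert-butyl 3a,5,6-tribromo-2,3,3a,4,7,7a-hexahydro-4,7-epithio-1H-indole-1-carboxylate 8,8-dioxide (endo adduct, racemic) | CC(C)(C)OC(=O)N1CC[C@]2(Br)[C@H]1[C@@H]1C(Br)=C(Br)[C@H]2S1(=O)=O
F4 | step 2 | tert-butyl cis-3a,5,6-tribromo-2,3,3a,7a-tetrahydro-1H-indole-1-carboxylate (racemic) | CC(C)(C)OC(=O)N1CC[C@@]2(Br)C=C(Br)C(Br)=C[C@@H]12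
F5 | step 3 | 5,6-dibromoindoline | Brc1cc2c(cc1Br)NCC2
F6 | step 3 | 5,6-dibromo-1H-indole | Brc1cc2cc[nH]c2cc1Br
F7 | step 4 | 5,6-dibromo-1-methyl-1H-indole | Cn1ccc2cc(Br)c(Br)cc12
F8 | step 4 | 5,6-dibromo-1-methylgramine | CN(C)Cc1cn(C)c2cc(Br)c(Br)cc12
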